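**Plan**

1. Retrosynthesis: the last cut is the C6–C7 bond together with the O6–C12 lactone bond (one operation); then the ester C–O bonds at C8, C14 and C9; then the C9–C10 bond (fragment union); then the C3–C4 bond and the two oxiranes of the C1–C6 part.
2. Enabling feature: C7 is the β-carbon and C6 the oxygen-bearing γ-carbon of the 7(11)-en-12,6-olide (butenolide), and both are members of the ten-membered carbocycle C1–C10. A C7 alkenyl metal held cis to the C12 ester that adds to a C6 aldehyde therefore closes the carbocycle and then the butenolide in one operation.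
3. Forward: fragment A (C1–C6, C10, C14) from a Heck diene and two Sharpless epoxidations; fragment B (C7–C9, C11–C13) as a tetrasubstituted β-stannyl enoate (masked iodide); union at C9–C10 by a first Ni/Cr coupling; the four esters are put on the open chain; both rings close in the last step.
4. Stereochemistry: C4/C5 then C2/C3 by Sharpless epoxidation (L- then D-tartrate); C8 by Zn–ProPhenol alkynylation; C9 by Felkin–Anh reduction of the C9 enone; the ester oxirane from methyl (S)-2-methylglycidate; C6 in the ring closure; Z C1=C10 from an α-iodo ylide Wittig reaction; C7=C11 geometry from the iodo-aldol.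

Key step: step 27

Remark: locants C1–C14 are those of the germacrane skeleton of the target (C12 = lactone carbonyl; C13 and C14 = the CH2O carbons on C11 and C10).
Assumption: the Zn/(R,R)-ProPhenol alkynylation of (2E)-but-2-enal is taken to give the (4S)-carbinol 15; if the sense proved opposite, the (S,S)-ligand would be used.

**Fragment A**

Step 1
Reactants: 1 but-2-yn-1-ol
Product: 2 (2Z)-3-iodobut-2-en-1-ol
Conditions: NaAlH2(OCH2CH2OMe)2, THF, 0 °C to rt; then I2, −78 to 0 °C
Reagents that add atoms: iodine, II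
Why: Hydroxyl-directed trans-hydroalumination of the propargylic alcohol puts aluminium on C3 cis to the CH2O group and iodinolysis proceeds with retention, fixing the Z geometry that becomes the cis relation of C3 and C6 on the 4,5-oxirane.

Step 2
Reactants: 2 (2Z)-3-iodobut-2-en-1-ol; 3 ethyl acrylate
Product: 4 ethyl (2E,4Z)-6-hydroxy-4-methylhexa-2,4-dienoate
Conditions: Pd(OAc)2 (cat.), Ag2CO3, DMF, rt
Reagents that add atoms: none
Why: Mizoroki–Heck reaction in which oxidative addition retains the Z alkenyl geometry, syn insertion and syn β-hydride elimination give the E enoate, and the silver salt suppresses isomerisation; no stereocentre is formed.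

Step 3
Reactants: 4 ethyl (2E,4Z)-6-hydroxy-4-methylhexa-2,4-dienoate
Product: 5 ethyl (2E)-3-[(2R,3S)-3-(hydroxymethyl)-2-methyloxiran-2-yl]prop-2-enoate
Conditions: Ti(OiPr)4, L-(+)-diisopropyl tartrate, tBuOOH, 4 Å MS, CH2Cl2, −20 °C
Reagents that add atoms: tert-butyl hydroperoxide, CC(C)(C)OO
Why: Sharpless asymmetric epoxidation in which the titanium tartrate bound to the C6 hydroxyl delivers oxygen to one face of the Z trisubstituted C4=C5 alkene (L-tartrate, the sense that converts nerol into (2S,3R)-epoxynerol), setting C4 and C5 while the electron-poor enoate alkene is left alone.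

Step 4
Reactants: 5 ethyl (2E)-3-[(2R,3S)-3-(hydroxymethyl)-2-methyloxiran-2-yl]prop-2-enoate
Product: 6 ethyl (2E)-3-[(2R,3S)-3-{[(4-methoxybenzyl)oxy]methyl}-2-methyloxiran-2-yl]prop-2-enoate
Conditions: 4-methoxybenzyl bromide, Ag2O, 4 Å MS, CH2Cl2, rt, dark
Reagents that add atoms: 4-methoxybenzyl bromide, COc1ccc(CBr)cc1
Why: Silver-oxide-mediated Williamson-type etherification without a free alkoxide, so that neither Payne rearrangement of the epoxy alcohol nor oxa-Michael addition to the enoate competes.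

Step 5
Reactants: 6 ethyl (2E)-3-[(2R,3S)-3-{[(4-methoxybenzyl)oxy]methyl}-2-methyloxiran-2-yl]prop-2-enoate
Product: 7 (2E)-3-[(2R,3S)-3-{[(4-methoxybenzyl)oxy]methyl}-2-methyloxiran-2-yl]prop-2-en-1-ol
Conditions: iBu2AlH, CH2Cl2, −78 °C
Reagents that add atoms: none
Why: 1,2-Reduction of the enoate by DIBAL-H to the E allylic alcohol, which is faster than hydride opening of the oxirane at −78 °C.

Step 6
Reactants: 7 (2E)-3-[(2R,3S)-3-{[(4-methoxybenzyl)oxy]methyl}-2-methyloxiran-2-yl]prop-2-en-1-ol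
Product: 8 [(2R,3S)-3-[(2S,3S)-3-{[(4-methoxybenzyl)oxy]methyl}-2-methyloxiran-2-yl]oxiran-2-yl]methanol
Conditions: Ti(OiPr)4, D-(−)-diisopropyl tartrate, tBuOOH, 4 Å MS, CH2Cl2, −20 °C
Reagents that add atoms: tert-butyl hydroperoxide, CC(C)(C)OO
Why: Second Sharpless asymmetric epoxidation, directed by the C1 hydroxyl to the E C2=C3 alkene, in which D-tartrate gives the (2R,3R)-type trans-epoxy alcohol under reagent control, setting C2 and C3 and turning any minor enantiomer from step 3 into a separable diastereomer.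

Step 7
Reactants: 8 [(2R,3S)-3-[(2S,3S)-3-{[(4-methoxybenzyl)oxy]methyl}-2-methyloxiran-2-yl]oxiran-2-yl]methanol
Product: 10 ethyl (2Z)-2-iodo-3-{(2R,3S)-3-[(2S,3S)-3-{[(4-methoxybenzyl)oxy]methyl}-2-methyloxiran-2-yl]oxiran-2-yl}prop-2-enoate, via bis-epoxy aldehyde 9 (not isolated)
Conditions: Dess–Martin periodinane, NaHCO3, CH2Cl2, 0 °C; then Ph3P=CHCO2Et/N-iodosuccinimide (premixed, CH2Cl2, −20 °C), 0 °C to rt
Reagents that add atoms: ethyl (triphenylphosphoranylidene)acetate, CCOC(=O)C=P(c1ccccc1)(c1ccccc1)c1ccccc1; N-iodosuccinimide, O=C1CCC(=O)N1I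
Why: Dess–Martin oxidation followed by Wittig olefination with the stabilised α-iodo ylide, which places the ester trans to the C2 substituent and so iodine cis to C2 (Z), the geometry required of C1=C10 once iodine is replaced by C9.

Step 8
Reactants: 10 ethyl (2Z)-2-iodo-3-(bis-oxiranyl)prop-2-enoate
Product: 11 (2Z)-2-iodo-3-{(2R,3S)-3-[(2S,3S)-3-{[(4-methoxybenzyl)oxy]methyl}-2-methyloxiran-2-yl]oxiran-2-yl}prop-2-en-1-ol
Conditions: iBu2AlH, CH2Cl2, −78 °C
Reagents that add atoms: none
Why: DIBAL-H reduction of the α-iodo enoate to the 2-iodoallylic alcohol (C14 carbinol), leaving the alkenyl iodide and both oxiranes intact at low temperature.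

Step 9
Reactants: 11 (2Z)-2-iodoallylic alcohol
Product: 12 fragment A, the C14 tert-butyldimethylsilyl ether of 11
Conditions: tBuMe2SiCl, imidazole, DMF, 0 °C
Reagents that add atoms: tert-butyldimethylsilyl chloride, CC(C)(C)[Si](C)(C)Cl
Why: Silylation of the primary allylic alcohol, so that a poor leaving group rather than the final ester sits β to the future alkenylchromium.

**Fragment B**

Step 10
Reactants: 13 (2E)-but-2-enal; 14 methyl propiolate
Product: 15 methyl (4S,5E)-4-hydroxyhept-5-en-2-ynoate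
Conditions: (R,R)-ProPhenol (cat.), Me2Zn, Ph3P=O (cat.), toluene, 0 °C
Reagents that add atoms: none
Why: Catalytic enantioselective alkynylation of an enal by the dinuclear zinc–ProPhenol alkynylzinc species, which differentiates the aldehyde faces and sets C8, the propenyl group being the latent C9 aldehyde.

Step 11
Reactants: 15 methyl (4S,5E)-4-hydroxyhept-5-en-2-ynoate
Product: 16 methyl (4S,5E)-4-[(triethylsilyl)oxy]hept-5-en-2-ynoate
Conditions: Et3SiCl, imidazole, CH2Cl2, 0 °C
Reagents that add atoms: chlorotriethylsilane, CC[Si](Cl)(CC)CC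
Why: Silylation of the secondary alcohol, which blocks lactonisation onto C12 and provides the non-chelating α-silyloxy group needed for the Felkin–Anh reduction in step 19.

Step 12
Reactants: 16 methyl (4S,5E)-4-[(triethylsilyl)oxy]hept-5-en-2-ynoate
Product: 17 methyl (2Z,4S,5E)-2-(hydroxymethyl)-3-iodo-4-[(triethylsilyl)oxy]hepta-2,5-dienoate
Conditions: MgI2, CH2O (monomeric, from cracked paraformaldehyde), CH2Cl2, 0 °C
Reagents that add atoms: formaldehyde, C=O; magnesium iodide, [Mg+2].[I-].[I-]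
Why: Iodo-aldol (β-iodo Morita–Baylis–Hillman) reaction in which iodide adds to C7 of the magnesium-activated ynoate and the β-iodo allenolate is hydroxymethylated at C11 anti to iodine, as in the kinetic Z-selective reaction of propiolates, so that iodine ends cis to the ester and C8 cis to C13; the reaction is kept cold and short to avoid iodide-mediated E/Z equilibration.

Step 13
Reactants: 17 methyl (2Z,4S,5E)-2-(hydroxymethyl)-3-iodo-4-[(triethylsilyl)oxy]hepta-2,5-dienoate
Product: 18 methyl (2Z,4S,5E)-2-(hydroxymethyl)-4-[(triethylsilyl)oxy]-3-(trimethylstannyl)hepta-2,5-dienoate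
Conditions: Me3SnSnMe3, Pd(PPh3)4 (cat.), toluene, 80 °C
Reagents that add atoms: hexamethylditin, C[Sn](C)(C)[Sn](C)(C)C
Why: Palladium-catalysed stannylation of the alkenyl iodide (Stille-type coupling with the distannane) with retention of geometry, which masks C7 so that the first Ni/Cr coupling cannot activate it, and which is run before acetylation because zerovalent palladium would ionise the allylic acetate.

Step 14
Reactants: 18 methyl (2Z,4S,5E)-2-(hydroxymethyl)-4-[(triethylsilyl)oxy]-3-(trimethylstannyl)hepta-2,5-dienoate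
Product: 19 methyl (2Z,4S,5E)-2-(acetoxymethyl)-4-[(triethylsilyl)oxy]-3-(trimethylstannyl)hepta-2,5-dienoate
Conditions: Ac2O, pyridine, DMAP (cat.), CH2Cl2, 0 °C
Reagents that add atoms: acetic anhydride, CC(=O)OC(C)=O
Why: Acetylation of the primary allylic alcohol installs the final C13 acetate.

Step 15
Reactants: 19 methyl (2Z,4S,5E)-2-(acetoxymethyl)-4-[(triethylsilyl)oxy]-3-(trimethylstannyl)hepta-2,5-dienoate
Product: 20 fragment B, methyl (2Z,4S)-2-(acetoxymethyl)-5-oxo-4-[(triethylsilyl)oxy]-3-(trimethylstannyl)pent-2-enoate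
Conditions: OsO4 (cat.), NaIO4, 2,6-lutidine, dioxane–H2O, rt
Reagents that add atoms: osmium tetroxide, O=[Os](=O)(=O)=O; sodium periodate, [Na+].[O-]I(=O)(=O)=O
Why: Lemieux–Johnson oxidative cleavage, in which the electron-rich disubstituted propenyl alkene is dihydroxylated and cleaved while the tetrasubstituted electron-poor stannyl enoate is inert, and 2,6-lutidine keeps the α-silyloxy aldehyde from epimerising.

**Acid component**

Step 16
Reactants: 21 methyl (2S)-2-methyloxirane-2-carboxylate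
Product: 22 potassium (2S)-2-methyloxirane-2-carboxylate
Conditions: KOH (1.0 equiv), MeOH, 0 °C; evaporation
Reagents that add atoms: potassium hydroxide, [K+].[OH-]
Why: Saponification at the acyl carbon leaves the quaternary oxirane stereocentre untouched, and the acid is kept as its salt so that it cannot open its own oxirane.

**Union and endgame**

Step 17
Reactants: 12 fragment A; 20 fragment B
Product: 23 open-chain C9 alcohol (both C9 epimers) with C7 SnMe3, C8 OSiEt3, C13 OAc, C14 OSitBuMe2 and C6 OPMB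
Conditions: CrCl2, NiCl2 (cat.), DMSO, rt
Reagents that add atoms: none
Why: Nozaki–Hiyama–Kishi coupling in which zerovalent nickel activates the C10–I bond, the alkenyl group passes to chromium with retention of geometry and adds to the C9 aldehyde without touching esters, oxiranes or the alkenylstannane; C9 is not controlled here and is set in step 19.

Step 18
Reactants: 23 open-chain C9 alcohol
Product: 24 C9 enone
Conditions: Dess–Martin periodinane, NaHCO3, CH2Cl2, 0 °C
Reagents that add atoms: none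
Why: Dess–Martin oxidation of the allylic alcohol converges both C9 epimers on one enone.

Step 19
Reactants: 24 C9 enone
Product: 25 (9R)-alcohol, 8,9-syn
Conditions: NaBH4, CeCl3·7H2O, MeOH, −78 °C
Reagents that add atoms: none
Why: Luche 1,2-reduction under Felkin–Anh control, in which hydride attacks anti to the C8–OSiEt3 bond and past the C8 hydrogen, not past the bulky C7 alkenyl group, giving the 8,9-syn (9R) carbinol.

Step 20
Reactants: 25 (9R)-alcohol; 22 potassium (2S)-2-methyloxirane-2-carboxylate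
Product: 26 C9 (2S)-2-methyloxirane-2-carboxylate ester
Conditions: 2,4,6-trichlorobenzoyl chloride, Et3N, DMAP, toluene, 0 °C to rt
Reagents that add atoms: none
Why: Yamaguchi esterification through the mixed anhydride acylates the hindered C9 alcohol with retention at C9 and at the oxirane stereocentre.

Step 21
Reactants: 26 C9 ester
Product: 27 C8,C14 diol
Conditions: Bu4NF, AcOH, THF, 0 °C to rt
Reagents that add atoms: none
Why: Buffered fluoride desilylation removes the C8 triethylsilyl and C14 tert-butyldimethylsilyl ethers, the acetic acid suppressing acyl migration and oxirane opening while the alkenylstannane and PMB ether stay inert.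

Step 22
Reactants: 27 C8,C14 diol
Product: 28 C14 3-methylbut-2-enoate with free C8 OH
Conditions: 3-methylbut-2-enoyl chloride, pyridine, CH2Cl2, −40 °C
Reagents that add atoms: 3-methylbut-2-enoyl chloride, CC(C)=CC(=O)Cl
Why: Chemoselective acylation of the primary allylic C14 alcohol beside the hindered secondary C8 alcohol, with pyridine rather than a trialkylamine to avoid deconjugation through the vinylketene.

Step 23
Reactants: 28 C14 ester with free C8 OH
Product: 29 tetra-ester alkenylstannane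
Conditions: Ac2O, pyridine, DMAP (cat.), CH2Cl2, 0 °C
Reagents that add atoms: acetic anhydride, CC(=O)OC(C)=O
Why: Acetylation of the remaining C8 alcohol completes the four esters while C7 is still the stannane, which does not react with DMAP.

Step 24
Reactants: 29 tetra-ester alkenylstannane
Product: 30 tetra-ester (Z)-β-iodo enoate
Conditions: I2, CH2Cl2, 0 °C
Reagents that add atoms: iodine, II
Why: Iododestannylation (ipso substitution with retention of geometry) unmasks the Z β-iodo enoate, the alkenyl–tin bond reacting far faster than the hindered or electron-poor alkenes.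

Step 25
Reactants: 30 tetra-ester (Z)-β-iodo enoate
Product: 31 C6 primary alcohol
Conditions: DDQ, CH2Cl2–pH 7 buffer, 0 °C
Reagents that add atoms: none
Why: Oxidative cleavage of the PMB ether under neutral conditions frees the C6 alcohol without harm to esters, oxiranes or the alkenyl iodide.

Step 26
Reactants: 31 C6 primary alcohol
Product: 32 C6 epoxy aldehyde
Conditions: Dess–Martin periodinane, NaHCO3, CH2Cl2, 0 °C
Reagents that add atoms: none
Why: Dess–Martin oxidation to the α,β-epoxy aldehyde, which cannot epimerise at C5 and is used at once.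

Step 27
Reactants: 32 C6 epoxy aldehyde
Product: 34 target CNP0279449.1, via macrocyclic hydroxy ester 33 (not isolated)
Conditions: CrCl2, NiCl2 (cat.), DMSO–THF, rt, slow addition (high dilution)
Reagents that add atoms: none
Why: Zerovalent nickel inserts into the C7–I bond of the (Z)-β-iodo enoate, the alkenyl group passes to trivalent chromium with retention of geometry, and the alkenylchromium adds to the C6 aldehyde (Nozaki–Hiyama–Kishi reaction; closest precedents are Ni/Cr macrocyclisations and the butenolide-forming coupling of (Z)-β-iodoacrylates with aldehydes). This C6–C7 bond formation closes the ten-membered carbocycle in a 10-exo-trig mode, and the chromium alkoxide of 33, held cis to the C12 methyl ester across C7=C11, then closes the butenolide by 5-exo-trig acyl substitution with loss of methoxide. The new C6 stereocentre is set by the C5 centre of the cis-4,5-oxirane together with the tether: C7 is tied through C8–C3 to the oxirane face remote from its oxygen and must attack anti to the C5–O bond, and of the two aldehyde rotamers the one with the chromium-bound oxygen outside the forming ring (anti to C4, aldehyde hydrogen over C3) should be favoured, giving the 5,6-syn (6R) alkoxide. The step needs selective activation of the C–I bond beside two allylic esters and a vinyl oxirane, which the much faster oxidative addition of the electron-poor β-iodo enoate at low nickel loading secures, and ring closure over oligomerisation, which high dilution and the chain-folding Z alkene, two oxiranes and C8/C9 substituents secure. Only O6 can lactonise, because C8 lies trans to the ester on C7=C11.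

**Compound list**

1 | but-2-yn-1-ol | CC#CCO | starting material
2 | (2Z)-3-iodobut-2-en-1-ol | C/C(I)=C/CO | intermediate
3 | ethyl acrylate | C=CC(=O)OCC | starting material
4 | ethyl (2E,4Z)-6-hydroxy-4-methylhexa-2,4-dienoate | CCOC(=O)/C=C/C(C)=C\CO | intermediate
5 | ethyl (2E)-3-[(2R,3S)-3-(hydroxymethyl)-2-methyloxiran-2-yl]prop-2-enoate | CCOC(=O)/C=C/[C@@]1(C)O[C@H]1CO | intermediate
6 | ethyl (2E)-3-[(2R,3S)-3-{[(4-methoxybenzyl)oxy]methyl}-2-methyloxiran-2-yl]prop-2-enoate | CCOC(=O)/C=C/[C@@]1(C)O[C@H]1COCc1ccc(OC)cc1 | intermediate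
7 | (2E)-3-[(2R,3S)-3-{[(4-methoxybenzyl)oxy]methyl}-2-methyloxiran-2-yl]prop-2-en-1-ol | OC/C=C/[C@@]1(C)O[C@H]1COCc1ccc(OC)cc1 | intermediate
8 | [(2R,3S)-3-[(2S,3S)-3-{[(4-methoxybenzyl)oxy]methyl}-2-methyloxiran-2-yl]oxiran-2-yl]methanol | OC[C@H]1O[C@@H]1[C@@]1(C)O[C@H]1COCc1ccc(OC)cc1 | intermediate
9 | bis-epoxy aldehyde (C1 aldehyde of 8, oxirane centres unchanged) | O=C[C@H]1O[C@@H]1[C@@]1(C)O[C@H]1COCc1ccc(OC)cc1 | intermediate (not isolated)
10 | ethyl (2Z)-2-iodo-3-{(2R,3S)-3-[(2S,3S)-3-{[(4-methoxybenzyl)oxy]methyl}-2-methyloxiran-2-yl]oxiran-2-yl}prop-2-enoate | CCOC(=O)/C(I)=C/[C@H]1O[C@@H]1[C@@]1(C)O[C@H]1COCc1ccc(OC)cc1 | intermediate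
11 | (2Z)-2-iodo-3-{(2R,3S)-3-[(2S,3S)-3-{[(4-methoxybenzyl)oxy]methyl}-2-methyloxiran-2-yl]oxiran-2-yl}prop-2-en-1-ol | OC/C(I)=C/[C@H]1O[C@@H]1[C@@]1(C)O[C@H]1COCc1ccc(OC)cc1 | intermediate
12 | fragment A: tert-butyldimethylsilyl ether of 11 (C14 OSitBuMe2, C10 iodide, C6 OPMB) | CC(C)(C)[Si](C)(C)OC/C(I)=C/[C@H]1O[C@@H]1[C@@]1(C)O[C@H]1COCc1ccc(OC)cc1 | intermediate
13 | (2E)-but-2-enal | C/C=C/C=O | starting material
14 | methyl propiolate | C#CC(=O)OC | starting material
15 | methyl (4S,5E)-4-hydroxyhept-5-en-2-ynoate | C/C=C/[C@H](O)C#CC(=O)OC | intermediate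
16 | methyl (4S,5E)-4-[(triethylsilyl)oxy]hept-5-en-2-ynoate | C/C=C/[C@H](O[Si](CC)(CC)CC)C#CC(=O)OC | intermediate
17 | methyl (2Z,4S,5E)-2-(hydroxymethyl)-3-iodo-4-[(triethylsilyl)oxy]hepta-2,5-dienoate | C/C=C/[C@H](O[Si](CC)(CC)CC)/C(I)=C(\CO)C(=O)OC | intermediate
18 | methyl (2Z,4S,5E)-2-(hydroxymethyl)-4-[(triethylsilyl)oxy]-3-(trimethylstannyl)hepta-2,5-dienoate | C/C=C/[C@H](O[Si](CC)(CC)CC)/C([Sn](C)(C)C)=C(\CO)C(=O)OC | intermediate
19 | methyl (2Z,4S,5E)-2-(acetoxymethyl)-4-[(triethylsilyl)oxy]-3-(trimethylstannyl)hepta-2,5-dienoate | C/C=C/[C@H](O[Si](CC)(CC)CC)/C([Sn](C)(C)C)=C(\COC(C)=O)C(=O)OC | intermediate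
20 | fragment B: methyl (2Z,4S)-2-(acetoxymethyl)-5-oxo-4-[(triethylsilyl)oxy]-3-(trimethylstannyl)pent-2-enoate | O=C[C@H](O[Si](CC)(CC)CC)/C([Sn](C)(C)C)=C(\COC(C)=O)C(=O)OC | intermediate
21 | methyl (2S)-2-methyloxirane-2-carboxylate | COC(=O)[C@]1(C)CO1 | starting material
22 | potassium (2S)-2-methyloxirane-2-carboxylate | [K+].[O-]C(=O)[C@]1(C)CO1 | intermediate
23 | open-chain C9 alcohol, mixture of C9 epimers (C7 SnMe3, C8 OSiEt3, C13 OAc, C14 OSitBuMe2, C6 OPMB) | COC(=O)/C(COC(C)=O)=C(\[Sn](C)(C)C)[C@@H](O[Si](CC)(CC)CC)C(O)/C(CO[Si](C)(C)C(C)(C)C)=C\[C@H]1O[C@@H]1[C@@]1(C)O[C@H]1COCc1ccc(OC)cc1 | intermediate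
24 | C9 enone of 23 | COC(=O)/C(COC(C)=O)=C(\[Sn](C)(C)C)[C@@H](O[Si](CC)(CC)CC)C(=O)/C(CO[Si](C)(C)C(C)(C)C)=C\[C@H]1O[C@@H]1[C@@]1(C)O[C@H]1COCc1ccc(OC)cc1 | intermediate
25 | (9R)-alcohol, 8,9-syn | COC(=O)/C(COC(C)=O)=C(\[Sn](C)(C)C)[C@@H](O[Si](CC)(CC)CC)[C@H](O)/C(CO[Si](C)(C)C(C)(C)C)=C\[C@H]1O[C@@H]1[C@@]1(C)O[C@H]1COCc1ccc(OC)cc1 | intermediate
26 | C9 (2S)-2-methyloxirane-2-carboxylate of 25 | COC(=O)/C(COC(C)=O)=C(\[Sn](C)(C)C)[C@@H](O[Si](CC)(CC)CC)[C@H](OC(=O)[C@]1(C)CO1)/C(CO[Si](C)(C)C(C)(C)C)=C\[C@H]1O[C@@H]1[C@@]1(C)O[C@H]1COCc1ccc(OC)cc1 | intermediate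
27 | C8,C14 diol of 26 | COC(=O)/C(COC(C)=O)=C(\[Sn](C)(C)C)[C@@H](O)[C@H](OC(=O)[C@]1(C)CO1)/C(CO)=C\[C@H]1O[C@@H]1[C@@]1(C)O[C@H]1COCc1ccc(OC)cc1 | intermediate
28 | C14 3-methylbut-2-enoate, C8 OH free | COC(=O)/C(COC(C)=O)=C(\[Sn](C)(C)C)[C@@H](O)[C@H](OC(=O)[C@]1(C)CO1)/C(COC(=O)C=C(C)C)=C\[C@H]1O[C@@H]1[C@@]1(C)O[C@H]1COCc1ccc(OC)cc1 | intermediate
29 | tetra-ester alkenylstannane (C8 OAc, C13 OAc, C9 and C14 esters, C7 SnMe3, C6 OPMB) | COC(=O)/C(COC(C)=O)=C(\[Sn](C)(C)C)[C@@H](OC(C)=O)[C@H](OC(=O)[C@]1(C)CO1)/C(COC(=O)C=C(C)C)=C\[C@H]1O[C@@H]1[C@@]1(C)O[C@H]1COCc1ccc(OC)cc1 | intermediate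
30 | tetra-ester (Z)-β-iodo enoate (C7 iodide) | COC(=O)/C(COC(C)=O)=C(\I)[C@@H](OC(C)=O)[C@H](OC(=O)[C@]1(C)CO1)/C(COC(=O)C=C(C)C)=C\[C@H]1O[C@@H]1[C@@]1(C)O[C@H]1COCc1ccc(OC)cc1 | intermediate
31 | C6 primary alcohol of 30 | COC(=O)/C(COC(C)=O)=C(\I)[C@@H](OC(C)=O)[C@H](OC(=O)[C@]1(C)CO1)/C(COC(=O)C=C(C)C)=C\[C@H]1O[C@@H]1[C@@]1(C)O[C@H]1CO | intermediate
32 | C6 epoxy aldehyde, seco precursor | COC(=O)/C(COC(C)=O)=C(\I)[C@@H](OC(C)=O)[C@H](OC(=O)[C@]1(C)CO1)/C(COC(=O)C=C(C)C)=C\[C@H]1O[C@@H]1[C@@]1(C)O[C@H]1C=O | intermediate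
33 | macrocyclic hydroxy ester (ten-membered carbocycle, (6R)-OH as chromium alkoxide, C12 methyl ester) | COC(=O)/C(COC(C)=O)=C1/[C@@H](OC(C)=O)[C@H](OC(=O)[C@]2(C)CO2)/C(COC(=O)C=C(C)C)=C\[C@H]2O[C@@H]2[C@@]2(C)O[C@H]2[C@@H]1O | intermediate (not isolated)
34 | CNP0279449.1: (2R,3S,4S,5S,6R,8R,9R,1(10)Z)-8,13-diacetoxy-2,3:4,5-diepoxy-14-(3-methylbut-2-enoyloxy)-9-[(2S)-2-methyloxirane-2-carbonyloxy]germacra-1(10),7(11)-dien-12,6-olide | CC(=O)OCC1=C2[C@@H](OC(C)=O)[C@H](OC(=O)[C@]3(C)CO3)/C(COC(=O)C=C(C)C)=C\[C@H]3O[C@@H]3[C@@]3(C)O[C@H]3[C@@H]2OC1=O | target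

**Step count**

Total: 27 steps. Longest linear sequence: 20 steps (steps 1–9, then 17–27, from but-2-yn-1-ol).

**Steps most likely to fail**

1. Step 27 (ring closure). The alkenylchromium may add to the wrong face of the C6 aldehyde, intermolecular coupling may outrun closure of the ten-membered ring, and zerovalent nickel may ionise the allylic C9 and C14 esters. Fallback, setting out from 26 and coming back at 34: the ring is closed before the C8 and C14 esters are in place, so that bulky silyl ethers change the folding of the chain and no primary allylic ester is present. I2 converts 26 into the alkenyl iodide F1; DDQ gives the C6 alcohol F2; Dess–Martin oxidation gives the aldehyde F3; CrCl2/NiCl2 closure with lactonisation gives the silyl-protected macrolactone F4; Bu4NF/AcOH gives the diol F5; 3-methylbut-2-enoyl chloride/pyridine gives the C14 ester F6; Ac2O/pyridine/DMAP then gives 34.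

2. Step 12 (iodo-aldol). The hydroxymethyl group may enter syn to iodine, or the product may equilibrate by iodide addition–elimination, so that iodine ends trans to the ester; MgI2 may also cleave the silyl ether. Fallback, setting out from 16 and coming back at 18: the alkene geometry is fixed by a chelated enolate instead. Conjugate addition of pyrrolidine to 16 and hydrolysis give the β-keto ester F7; NaH and 4-methoxybenzyl chloromethyl ether give the C-alkylated keto ester F8; aqueous LiOH/Tf2O in toluene gives the Z enol triflate F9 through the lithium-chelated enolate (triflate cis to the ester); Me3SnSnMe3, Pd(PPh3)4 and LiCl give the stannane F10; DDQ removes the PMB group to give 18.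

3. Step 17 (first Ni/Cr coupling). The C10 alkenylchromium may expel the allylic C2–C3 oxirane oxygen (allene formation), and aldehyde 20 may epimerise at C8 or enolise before it couples. Fallback, setting out from 7 and coming back at 23: the coupling is done before the 2,3-oxirane exists, and that oxirane is then introduced under reagent control. Dess–Martin oxidation of 7 gives the dienal F11; the α-iodo ylide of step 7 gives the iodo dienoate F12; iBu2AlH gives the alcohol F13; tBuMe2SiCl gives the silyl ether F14; CrCl2/NiCl2 coupling with 20 gives the diene alcohol F15; Shi epoxidation (D-fructose-derived ketone, Oxone, buffered) of the E disubstituted C2=C3 alkene, the more electron-rich alkene and remote from the two allylic oxygens on C1=C10, then gives 23.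

Further compounds
F1 | step 27 | C7 iodide of 26 (C8 OSiEt3, C14 OSitBuMe2, C6 OPMB) | COC(=O)/C(COC(C)=O)=C(\I)[C@@H](O[Si](CC)(CC)CC)[C@H](OC(=O)[C@]1(C)CO1)/C(CO[Si](C)(C)C(C)(C)C)=C\[C@H]1O[C@@H]1[C@@]1(C)O[C@H]1COCc1ccc(OC)cc1
F2 | step 27 | C6 alcohol of F1 | COC(=O)/C(COC(C)=O)=C(\I)[C@@H](O[Si](CC)(CC)CC)[C@H](OC(=O)[C@]1(C)CO1)/C(CO[Si](C)(C)C(C)(C)C)=C\[C@H]1O[C@@H]1[C@@]1(C)O[C@H]1CO
F3 | step 27 | C6 aldehyde of F2 | COC(=O)/C(COC(C)=O)=C(\I)[C@@H](O[Si](CC)(CC)CC)[C@H](OC(=O)[C@]1(C)CO1)/C(CO[Si](C)(C)C(C)(C)C)=C\[C@H]1O[C@@H]1[C@@]1(C)O[C@H]1C=O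
F4 | step 27 | macrolactone with C8 OSiEt3 and C14 OSitBuMe2 | CC(=O)OCC1=C2[C@@H](O[Si](CC)(CC)CC)[C@H](OC(=O)[C@]3(C)CO3)/C(CO[Si](C)(C)C(C)(C)C)=C\[C@H]3O[C@@H]3[C@@]3(C)O[C@H]3[C@@H]2OC1=O
F5 | step 27 | macrolactone C8,C14 diol | CC(=O)OCC1=C2[C@@H](O)[C@H](OC(=O)[C@]3(C)CO3)/C(CO)=C\[C@H]3O[C@@H]3[C@@]3(C)O[C@H]3[C@@H]2OC1=O
F6 | step 27 | macrolactone C14 3-methylbut-2-enoate with free C8 OH | CC(=O)OCC1=C2[C@@H](O)[C@H](OC(=O)[C@]3(C)CO3)/C(COC(=O)C=C(C)C)=C\[C@H]3O[C@@H]3[C@@]3(C)O[C@H]3[C@@H]2OC1=O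
F7 | step 12 | methyl (4S,5E)-3-oxo-4-[(triethylsilyl)oxy]hept-5-enoate | C/C=C/[C@H](O[Si](CC)(CC)CC)C(=O)CC(=O)OC
F8 | step 12 | methyl (4S,5E)-2-{[(4-methoxybenzyl)oxy]methyl}-3-oxo-4-[(triethylsilyl)oxy]hept-5-enoate (C2 epimers) | C/C=C/[C@H](O[Si](CC)(CC)CC)C(=O)C(COCc1ccc(OC)cc1)C(=O)OC
F9 | step 12 | Z enol triflate of F8 (triflate cis to the ester) | C/C=C/[C@H](O[Si](CC)(CC)CC)/C(OS(=O)(=O)C(F)(F)F)=C(\COCc1ccc(OC)cc1)C(=O)OC
F10 | step 12 | PMB ether of 18 | C/C=C/[C@H](O[Si](CC)(CC)CC)/C([Sn](C)(C)C)=C(\COCc1ccc(OC)cc1)C(=O)OC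
F11 | step 17 | (2E)-3-[(2R,3S)-3-{[(4-methoxybenzyl)oxy]methyl}-2-methyloxiran-2-yl]prop-2-enal | O=C/C=C/[C@@]1(C)O[C@H]1COCc1ccc(OC)cc1
F12 | step 17 | ethyl (2Z,4E)-2-iodo-5-(epoxide)penta-2,4-dienoate | CCOC(=O)/C(I)=C/C=C/[C@@]1(C)O[C@H]1COCc1ccc(OC)cc1
F13 | step 17 | (2Z,4E)-2-iodo-5-(epoxide)penta-2,4-dien-1-ol | OC/C(I)=C/C=C/[C@@]1(C)O[C@H]1COCc1ccc(OC)cc1
F14 | step 17 | tert-butyldimethylsilyl ether of F13 | CC(C)(C)[Si](C)(C)OC/C(I)=C/C=C/[C@@]1(C)O[C@H]1COCc1ccc(OC)cc1
F15 | step 17 | coupled C9 alcohol (C9 epimers) with C2=C3 alkene in place of the 2,3-oxirane | COC(=O)/C(COC(C)=O)=C(\[Sn](C)(C)C)[C@@H](O[Si](CC)(CC)CC)C(O)/C(CO[Si](C)(C)C(C)(C)C)=C\C=C\[C@@]1(C)O[C@H]1COCc1ccc(OC)cc1
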